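Late in a run the target is still exposed to the reagent that made it, which turns it into over-reacted product. What we collect at the end therefore depends on how much reagent has crossed over by then.

| flask | starting material | reagent in the second phase | time | volume of the second phase over the first |
|---|---|---|---|---|
| epsilon | 0.25 M | 1.20 equiv | 30 h | 1.0 |
| beta | 0.25 M | 2.00 equiv | 30 h | 1.0 |
| delta | 0.25 M | 2.50 equiv | 30 h | 1.0 |
| alpha | 0.25 M | 4.00 equiv | 30 h | 1.0 |
| gamma | 0.25 M | 6.00 equiv | 30 h | 1.0 |

    reagent in the reaction phase ⇌ reagent in the second phase, rate k1*([reagent in the reaction phase] - [reagent in the second phase]/K1) per volume of the first phase (K1 = 23, k1 = 0.18 h⁻¹)
    starting material + reagent in the reaction phase → target (k2 = 4.2 L mol⁻¹ h⁻¹)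
    reagent in the reaction phase + target → over-reacted product (k3 = 16 L mol⁻¹ h⁻¹)

- in the second phase: reagent in the second phase; everything else is in the first
- charges count per volume of the first phase; a concentration in a rate is the amount of a species over the volume of its own phase; every rate counts per litre of the first phase
- "hardly changes" means that all values lie within two and a half points (for a concentration: within two and a half percent of the largest)
- run time (epsilon): 30 h

* amount of target at the end, in percent of the starting material charged for epsilon, beta, delta, alpha, gamma, in this order
* how that number moves from the first to the last of them (falls all the way / rises, then falls / rises all the way / hardly changes / falls, then rises)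

We start from the balance of the starting material, the limiting reagent in each flask, since every charge of reagent exceeds one equivalent. Each target formed has taken one reagent and each over-reacted product two. The supply comes from the second phase, which empties slowly. If nothing came back, the share crossing in the run would be φ, the delivery share, equal to 20.9 %. Multiplied by the equivalents charged, this gives one number, N: reagent delivered as a percentage of the starting material.

Both steps use the same reagent, so its concentration cancels from their ratio, and the selectivity factor r = k3/k2 = 3.81 sets the path. With a as the fraction of starting material left, the target peaks at a = 0.621, where it is 16.3 % of the charge. Reaching that point costs N* = 59.4 %. Epsilon has N = 25.1 %, below it, and gamma has 126 %, above it. So we expect the row to rise and then fall, turning near 2.84 equivalents.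

One number was not quite enough: it needed r beside it. Reagent also returns to the second phase, and at the start k1 is 14.6 % of the total loss rate of the reaction-phase reagent, k1 + k2·[starting material]. N is therefore a ceiling, and we place the turn somewhat higher. Our reckoning stops there.

The forecast commits to 11.9 %, 14.9 %, 15.8 %, 16 % and 13 %, shape "rises, then falls", holding that “Selectivity does not depend on the feed”.

The flasks give 12.0 %, 15.0 %, 15.9 %, 16.0 % and 13.0 %, shape "rises, then falls", with the turn read at 3.3 equiv. The forecast's shape stands while the row spans that turn.

In epsilon at 30.0 h, the reagent in the reaction phase is made 0.993 times as fast as it is used. It stands at 0.00126 M, a quasi-steady state. There the second phase keeps 81.4 % of its charge, so 22.3 % has crossed, under the ceiling of 25.1 %, and target plus twice the over-reacted product comes to 21.8 %. In gamma the ceiling is 126 %, 111 % has crossed, and the same sum comes to 108 %.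

The numbers of this flask come from no measurement; what happens was integrated by code.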